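**Retrosynthetic overview**
- Target ⇐ global O-desilylation ⇐ Heck coupling of a cis-7-bromo-2,3-diaryl-1,4-benzodioxane with 3,5-bis(silyloxy)styrene (installs the stilbene last).
- cis-Bromide ⇐ C2 stereo-editing of the ring-expansion product: oxidation to the C2 ketal, then hydride delivery anti to the C3 aryl group.
- Key step: three-atom ring expansion of an enantiopure trans-stilbene oxide (oxirane → 1,4-dioxane) by an ortho-quinone diazide. The epoxide oxygen stays on C3, so C3 comes from the epoxide and the ring A substitution pattern from the diazide.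
- Epoxide ⇐ Shi epoxidation ⇐ Heck coupling of silylated 4-bromocatechol with the same styrene; diazide ⇐ 4-bromoaniline (ortho-hydroxylation, diazotisation).
- Ring order: all benzene rings are bought (catechol, resorcinol, 4-bromoaniline); the oxirane is made first and then enlarged to the dioxane ring; the vinyl carbons come from vinyl bromide.

Assumption: the SMILES is read as the 2,3-cis isomer. Numbering used throughout: O1, C2 (R, carries the 3,4-dihydroxyphenyl ring B), C3 (S, carries the 3,5-dihydroxyphenyl ring C), O4, styryl (ring D) on C7 of ring A, para to O4. TIPS = triisopropylsilyl, Bpin = pinacolboryl.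

**Route**

Step 1
Reactants: 1 catechol
Product: 2 4-bromocatechol
Conditions: NBS (1.0 equiv), HBF4·OEt2, MeCN, −30 °C to rt
Reagents that add atoms: N-bromosuccinimide, O=C1CCC(=O)N1Br
Why: Electrophilic aromatic bromination of the electron-rich ring goes para to a hydroxyl group, and one equivalent of acid-activated NBS stops at the 4-bromide.

Step 2
Reactants: 2 4-bromocatechol
Product: 3 4-bromo-1,2-bis(triisopropylsilyloxy)benzene
Conditions: TIPSCl (2.5 equiv), imidazole (5 equiv), DMAP (cat.), DMF, 50 °C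
Reagents that add atoms: triisopropylsilyl chloride, CC(C)[Si](Cl)(C(C)C)C(C)C
Why: Imidazole-promoted O-silylation of both phenols gives bulky silyl ethers that survive the basic, oxidative and Lewis-acidic steps ahead and fall to fluoride at the end.

Step 3
Reactants: 4 resorcinol
Product: 5 1,3-bis(triisopropylsilyloxy)benzene
Conditions: TIPSCl (2.3 equiv), imidazole (4.5 equiv), DMF, rt
Reagents that add atoms: triisopropylsilyl chloride, CC(C)[Si](Cl)(C(C)C)C(C)C
Why: Standard phenol O-silylation, which also turns the two oxygens into the steric blocking groups needed for step 4.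

Step 4
Reactants: 5 1,3-bis(triisopropylsilyloxy)benzene
Product: 6 2-[3,5-bis(triisopropylsilyloxy)phenyl]-4,4,5,5-tetramethyl-1,3,2-dioxaborolane
Conditions: B2pin2 (1.0 equiv), [Ir(cod)(OMe)]2 (1 mol%), 4,4'-di-tert-butyl-2,2'-bipyridine (2 mol%), cyclohexane, 80 °C
Reagents that add atoms: bis(pinacolato)diboron, CC1(C)OB(OC1(C)C)B1OC(C)(C)C(C)(C)O1
Why: Iridium-catalysed aromatic C–H borylation is sterically controlled, so only C5, the single C–H without an ortho substituent, reacts.

Step 5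
Reactants: 6 2-[3,5-bis(triisopropylsilyloxy)phenyl]-4,4,5,5-tetramethyl-1,3,2-dioxaborolane; 7 vinyl bromide
Product: 8 3,5-bis(triisopropylsilyloxy)styrene
Conditions: Pd(dppf)Cl2 (3 mol%), K3PO4 (3 equiv), vinyl bromide (3 equiv, THF solution), THF/H2O 10:1, 60 °C, sealed vessel
Reagents that add atoms: none
Why: Suzuki–Miyaura coupling of the aryl boronate with vinyl bromide forms the aryl–vinyl bond at the only reactive site.

Step 6
Reactants: 3 4-bromo-1,2-bis(triisopropylsilyloxy)benzene; 8 3,5-bis(triisopropylsilyloxy)styrene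
Product: 9 (E)-1-[3,4-bis(triisopropylsilyloxy)phenyl]-2-[3,5-bis(triisopropylsilyloxy)phenyl]ethene
Conditions: Pd2(dba)3 (2.5 mol%), P(t-Bu)3·HBF4 (10 mol%), Cy2NMe (1.5 equiv), 1,4-dioxane, 90 °C
Reagents that add atoms: none
Why: Mizoroki–Heck reaction in which the aryl palladium species adds to the unsubstituted alkene carbon and syn β-hydride elimination gives the E stilbene.

Step 7
Reactants: 9 (E)-1-[3,4-bis(triisopropylsilyloxy)phenyl]-2-[3,5-bis(triisopropylsilyloxy)phenyl]ethene
Product: 10 (2S,3S)-2-[3,4-bis(triisopropylsilyloxy)phenyl]-3-[3,5-bis(triisopropylsilyloxy)phenyl]oxirane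
Conditions: L-fructose-derived enantiomer of the Shi ketone (30 mol%), KHSO5 (as Oxone, 1.6 equiv), K2CO3, Bu4NHSO4 (cat.), MeCN/dimethoxymethane–aq. Na2B4O7 buffer (pH 10.5), 0 °C; chromatography on Et3N-deactivated silica
Reagents that add atoms: potassium peroxymonosulfate, [K+].[O-]S(=O)(=O)OO
Why: Shi asymmetric epoxidation, in which the chiral dioxirane transfers oxygen to one face of the trans alkene through a spiro transition state and sets both epoxide carbons as S (mirror image of the R,R outcome given by the D-fructose ketone with trans-stilbenes), the C3 centre made here being carried unchanged to the target.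

Step 8
Reactants: 11 4-bromoaniline
Product: 13 2-amino-5-bromophenol, via diborylated aniline 12 (not isolated)
Conditions: HBpin (10 mol%), B2pin2 (1.1 equiv), [Ir(cod)(OMe)]2 (1.5 mol%), 3,4,7,8-tetramethyl-1,10-phenanthroline (3 mol%), THF, 80 °C; then NaBO3·4H2O, THF/H2O, rt
Reagents that add atoms: bis(pinacolato)diboron, CC1(C)OB(OC1(C)C)B1OC(C)(C)C(C)(C)O1 (boron carried only in 12); sodium perborate, [Na+].[O-]OB=O
Why: Iridium-catalysed C–H borylation is steered ortho to nitrogen by the N-boryl group formed in situ (the C–H bonds next to bromine are shielded), and perborate then oxidises the C–B bond to C–OH at the same position while water frees the amine.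

Step 9
Reactants: 13 2-amino-5-bromophenol
Product: 14 3-bromo-6-diazocyclohexa-2,4-dien-1-one
Conditions: t-BuONO (1.2 equiv), AcOH (cat.), THF, 0 °C, dark; precipitated with cold pentane and used at once
Reagents that add atoms: tert-butyl nitrite, CC(C)(C)ON=O
Why: Diazotisation of the ortho-aminophenol with an alkyl nitrite gives the diazonium phenolate, which is the neutral ortho-quinone diazide with bromine para to the diazo carbon.

Step 10
Reactants: 10 (2S,3S)-2-[3,4-bis(triisopropylsilyloxy)phenyl]-3-[3,5-bis(triisopropylsilyloxy)phenyl]oxirane; 14 3-bromo-6-diazocyclohexa-2,4-dien-1-one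
Product: 15 (3S)-7-bromo-2-[3,4-bis(triisopropylsilyloxy)phenyl]-3-[3,5-bis(triisopropylsilyloxy)phenyl]-2,3-dihydro-1,4-benzodioxine as a mixture of C2 epimers
Conditions: [CpRu(CH3CN)3]PF6 (5 mol%), 1,10-phenanthroline (5 mol%), CH2Cl2, 40 °C, slow addition of 14 (1.5 equiv), dark
Reagents that add atoms: none
Why: Proposed new method: the ruthenium carbene formed from 14 is attacked by the epoxide oxygen to give an oxonium ylide that is, after rearomatisation of ring A, a phenoxide tethered to an O-aryl oxiranium ion; the C2–O bond (benzylic to the 4-silyloxyphenyl ring B) ionises while the C3–O bond (next to the electron-poor 3,5-disilyloxyphenyl ring C) stays intact, and the phenoxide closes on C2, so the oxirane is enlarged by three atoms to the 1,4-dioxane ring in a stepwise ionic, non-pericyclic ring expansion that keeps the epoxide oxygen and the S configuration on C3, fixes the ring A pattern (the oxygen on C3 is para to Br because N2 left from that carbon) and leaves C2 as an epimer mixture corrected in step 11; the closest known reaction type is the three-atom ring expansion of epoxides to 1,4-dioxenes by metal carbenes of α-diazo-β-keto esters under [CpRu(CH3CN)3]PF6/1,10-phenanthroline catalysis.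

Step 11
Reactants: 15 (3S)-7-bromo-2-[3,4-bis(triisopropylsilyloxy)phenyl]-3-[3,5-bis(triisopropylsilyloxy)phenyl]-2,3-dihydro-1,4-benzodioxine as a mixture of C2 epimers
Product: 17 (2R,3S)-7-bromo-2-[3,4-bis(triisopropylsilyloxy)phenyl]-3-[3,5-bis(triisopropylsilyloxy)phenyl]-2,3-dihydro-1,4-benzodioxine, via C2 methoxy ketal 16 (not isolated)
Conditions: DDQ (1.3 equiv), CH2Cl2/MeOH 10:1, 0 °C; filter through basic alumina, concentrate; then Et3SiH (3 equiv), BF3·OEt2 (1.5 equiv), CH2Cl2, −78 °C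
Reagents that add atoms: methanol, CO (carried only in 16)
Why: DDQ abstracts hydride from the only activated benzylic ether C–H (C2, next to the 4-silyloxyphenyl ring) and methanol traps the cation as the ketal, after which ionic hydrogenation of the re-formed C2 oxocarbenium ion delivers hydride anti to the pseudoaxial C3 aryl group, so both C2 epimers converge on the 2,3-cis (2R,3S) product while C3 is untouched.

Step 12
Reactants: 17 (2R,3S)-7-bromo-2-[3,4-bis(triisopropylsilyloxy)phenyl]-3-[3,5-bis(triisopropylsilyloxy)phenyl]-2,3-dihydro-1,4-benzodioxine; 8 3,5-bis(triisopropylsilyloxy)styrene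
Product: 18 (2R,3S)-2-[3,4-bis(triisopropylsilyloxy)phenyl]-3-[3,5-bis(triisopropylsilyloxy)phenyl]-7-[(E)-2-[3,5-bis(triisopropylsilyloxy)phenyl]ethenyl]-2,3-dihydro-1,4-benzodioxine
Conditions: Pd2(dba)3 (2.5 mol%), P(t-Bu)3·HBF4 (10 mol%), Cy2NMe (1.5 equiv), 1,4-dioxane, 90 °C
Reagents that add atoms: none
Why: Mizoroki–Heck coupling of the aryl bromide with the terminal styrene gives the E stilbene, and the fully silylated cis-benzodioxane has no free phenol through which C2 could epimerise.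

Step 13
Reactants: 18 (2R,3S)-2-[3,4-bis(triisopropylsilyloxy)phenyl]-3-[3,5-bis(triisopropylsilyloxy)phenyl]-7-[(E)-2-[3,5-bis(triisopropylsilyloxy)phenyl]ethenyl]-2,3-dihydro-1,4-benzodioxine
Product: 19 (2R,3S)-2-(3,4-dihydroxyphenyl)-3-(3,5-dihydroxyphenyl)-7-[(E)-2-(3,5-dihydroxyphenyl)ethenyl]-2,3-dihydro-1,4-benzodioxine
Conditions: Bu4NF (7 equiv), AcOH (7 equiv), THF, 0 °C to rt
Reagents that add atoms: none
Why: Fluoride cleaves the six aryl Si–O bonds, and acetic acid buffering keeps the phenols protonated so that no quinone-methide ring opening (cis to trans epimerisation at C2) occurs.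

**Compound list**

1 | catechol | Oc1ccccc1O | starting material
2 | 4-bromocatechol | Oc1ccc(Br)cc1O | intermediate
3 | 4-bromo-1,2-bis(triisopropylsilyloxy)benzene | CC(C)[Si](C(C)C)(C(C)C)Oc1ccc(Br)cc1O[Si](C(C)C)(C(C)C)C(C)C | intermediate
4 | resorcinol | Oc1cccc(O)c1 | starting material
5 | 1,3-bis(triisopropylsilyloxy)benzene | CC(C)[Si](C(C)C)(C(C)C)Oc1cccc(O[Si](C(C)C)(C(C)C)C(C)C)c1 | intermediate
6 | 2-[3,5-bis(triisopropylsilyloxy)phenyl]-4,4,5,5-tetramethyl-1,3,2-dioxaborolane | CC(C)[Si](C(C)C)(C(C)C)Oc1cc(O[Si](C(C)C)(C(C)C)C(C)C)cc(c1)B1OC(C)(C)C(C)(C)O1 | intermediate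
7 | vinyl bromide | C=CBr | starting material
8 | 3,5-bis(triisopropylsilyloxy)styrene | C=Cc1cc(O[Si](C(C)C)(C(C)C)C(C)C)cc(O[Si](C(C)C)(C(C)C)C(C)C)c1 | intermediate
9 | (E)-1-[3,4-bis(triisopropylsilyloxy)phenyl]-2-[3,5-bis(triisopropylsilyloxy)phenyl]ethene | CC(C)[Si](C(C)C)(C(C)C)Oc1ccc(/C=C/c2cc(O[Si](C(C)C)(C(C)C)C(C)C)cc(O[Si](C(C)C)(C(C)C)C(C)C)c2)cc1O[Si](C(C)C)(C(C)C)C(C)C | intermediate
10 | (2S,3S)-2-[3,4-bis(triisopropylsilyloxy)phenyl]-3-[3,5-bis(triisopropylsilyloxy)phenyl]oxirane | CC(C)[Si](C(C)C)(C(C)C)Oc1ccc(cc1O[Si](C(C)C)(C(C)C)C(C)C)[C@@H]1O[C@H]1c1cc(O[Si](C(C)C)(C(C)C)C(C)C)cc(O[Si](C(C)C)(C(C)C)C(C)C)c1 | intermediate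
11 | 4-bromoaniline | Nc1ccc(Br)cc1 | starting material
12 | 4-bromo-N,2-bis(4,4,5,5-tetramethyl-1,3,2-dioxaborolan-2-yl)aniline | CC1(C)OB(Nc2ccc(Br)cc2B2OC(C)(C)C(C)(C)O2)OC1(C)C | intermediate
13 | 2-amino-5-bromophenol | Nc1ccc(Br)cc1O | intermediate
14 | 3-bromo-6-diazocyclohexa-2,4-dien-1-one (ortho-quinone diazide) | O=C1C=C(Br)C=CC1=[N+]=[N-] | intermediate
15 | (3S)-7-bromo-2-[3,4-bis(triisopropylsilyloxy)phenyl]-3-[3,5-bis(triisopropylsilyloxy)phenyl]-2,3-dihydro-1,4-benzodioxine, C2 epimer mixture | Brc1ccc2c(c1)OC(c1ccc(O[Si](C(C)C)(C(C)C)C(C)C)c(O[Si](C(C)C)(C(C)C)C(C)C)c1)[C@H](c1cc(O[Si](C(C)C)(C(C)C)C(C)C)cc(O[Si](C(C)C)(C(C)C)C(C)C)c1)O2 | intermediate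
16 | (3S)-7-bromo-2-methoxy-2-[3,4-bis(triisopropylsilyloxy)phenyl]-3-[3,5-bis(triisopropylsilyloxy)phenyl]-2,3-dihydro-1,4-benzodioxine, C2 epimer mixture | Brc1ccc2c(c1)OC(OC)(c1ccc(O[Si](C(C)C)(C(C)C)C(C)C)c(O[Si](C(C)C)(C(C)C)C(C)C)c1)[C@H](c1cc(O[Si](C(C)C)(C(C)C)C(C)C)cc(O[Si](C(C)C)(C(C)C)C(C)C)c1)O2 | intermediate
17 | (2R,3S)-7-bromo-2-[3,4-bis(triisopropylsilyloxy)phenyl]-3-[3,5-bis(triisopropylsilyloxy)phenyl]-2,3-dihydro-1,4-benzodioxine (2,3-cis) | Brc1ccc2c(c1)O[C@H](c1ccc(O[Si](C(C)C)(C(C)C)C(C)C)c(O[Si](C(C)C)(C(C)C)C(C)C)c1)[C@H](c1cc(O[Si](C(C)C)(C(C)C)C(C)C)cc(O[Si](C(C)C)(C(C)C)C(C)C)c1)O2 | intermediate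
18 | (2R,3S)-2-[3,4-bis(triisopropylsilyloxy)phenyl]-3-[3,5-bis(triisopropylsilyloxy)phenyl]-7-[(E)-2-[3,5-bis(triisopropylsilyloxy)phenyl]ethenyl]-2,3-dihydro-1,4-benzodioxine | CC(C)[Si](C(C)C)(C(C)C)Oc1cc(O[Si](C(C)C)(C(C)C)C(C)C)cc(/C=C/c2ccc3c(c2)O[C@H](c2ccc(O[Si](C(C)C)(C(C)C)C(C)C)c(O[Si](C(C)C)(C(C)C)C(C)C)c2)[C@H](c2cc(O[Si](C(C)C)(C(C)C)C(C)C)cc(O[Si](C(C)C)(C(C)C)C(C)C)c2)O3)c1 | intermediate
19 | (2R,3S)-2-(3,4-dihydroxyphenyl)-3-(3,5-dihydroxyphenyl)-7-[(E)-2-(3,5-dihydroxyphenyl)ethenyl]-2,3-dihydro-1,4-benzodioxine (CNP0283264.2) | Oc1cc(O)cc(/C=C/c2ccc3c(c2)O[C@H](c2ccc(O)c(O)c2)[C@H](c2cc(O)cc(O)c2)O3)c1 | target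

**Totals and risks**

Total step count: 13. Longest linear sequence: 9 steps (resorcinol through steps 3, 4, 5, 6, 7, 10, 11, 12, 13).

The three steps most likely to fail:

Step 10 (the proposed new ring expansion). The carbene may instead deoxygenate the epoxide back to stilbene 9, the zwitterion may undergo a 1,2-hydride shift and close to a 2,2-disubstituted 1,3-benzodioxole, or the free ketocarbene may undergo Wolff ring contraction or attack an arene. The fallback uses known chemistry, sets out from 14 and 10 and comes back at 15. Quinone diazide 14 is treated with KI in aqueous H2SO4 (protonation to the diazonium ion, iodide for N2) to give 5-bromo-2-iodophenol F1. F1 with a catalytic amount of Cs2CO3 in toluene at 80 °C opens epoxide 10 at the 4-silyloxybenzylic carbon to give (1S)-2-(5-bromo-2-iodophenoxy)-2-[3,4-bis(triisopropylsilyloxy)phenyl]-1-[3,5-bis(triisopropylsilyloxy)phenyl]ethanol F2, whose carbinol centre still carries the epoxide oxygen. CuI, 3,4,7,8-tetramethyl-1,10-phenanthroline and Cs2CO3 in toluene at 100 °C then close the ring by intramolecular O-arylation at the C–I bond (retention at C3, C–Br untouched) to give 15, whose C2 configuration is set in step 11 as before.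

Step 11 (C2 stereo-editing). The C2 oxocarbenium ion could lose the C3 proton to the achiral 2,3-diaryl-1,4-benzodioxin (loss of the C3 configuration), open by endocyclic C–O cleavage, or take hydride with poor facial selectivity. The fallback replaces cation reduction by an SN2 ring closure, sets out from 15 and comes back at 17. DDQ in wet CH2Cl2 gives the hemiketal, which reacts as its open form (S)-2-(4-bromo-2-hydroxyphenoxy)-1-[3,4-bis(triisopropylsilyloxy)phenyl]-2-[3,5-bis(triisopropylsilyloxy)phenyl]ethanone F3. KBH(s-Bu)3 in THF at −78 °C reduces the ketone under Felkin–Anh control to the threo alcohol (1S,2S)-2-(4-bromo-2-hydroxyphenoxy)-1-[3,4-bis(triisopropylsilyloxy)phenyl]-2-[3,5-bis(triisopropylsilyloxy)phenyl]ethanol F4. PPh3 and DIAD in THF at 0 °C close the ring by intramolecular Mitsunobu etherification with inversion at the carbinol carbon to give 17.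

Step 8 (one-pot directed borylation and oxidation). The electron-rich aminophenol may be over-oxidised, or the ortho-boronate may protodeboronate before oxidation. The fallback is a Boyland–Sims oxidation, sets out from 11 and comes back at 13. K2S2O8 in aqueous KOH at rt attacks ortho to nitrogen (para is blocked) to give potassium 2-amino-5-bromophenyl sulfate F5, which hot aqueous HCl hydrolyses to 13.

**Further compounds**

F1 | step 10 | 5-bromo-2-iodophenol | Oc1cc(Br)ccc1I
F2 | step 10 | (1S)-2-(5-bromo-2-iodophenoxy)-2-[3,4-bis(triisopropylsilyloxy)phenyl]-1-[3,5-bis(triisopropylsilyloxy)phenyl]ethanol, C2 epimer mixture | O[C@H](C(Oc1cc(Br)ccc1I)c1ccc(O[Si](C(C)C)(C(C)C)C(C)C)c(O[Si](C(C)C)(C(C)C)C(C)C)c1)c1cc(O[Si](C(C)C)(C(C)C)C(C)C)cc(O[Si](C(C)C)(C(C)C)C(C)C)c1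
F3 | step 11 | (S)-2-(4-bromo-2-hydroxyphenoxy)-1-[3,4-bis(triisopropylsilyloxy)phenyl]-2-[3,5-bis(triisopropylsilyloxy)phenyl]ethanone | O=C(c1ccc(O[Si](C(C)C)(C(C)C)C(C)C)c(O[Si](C(C)C)(C(C)C)C(C)C)c1)[C@@H](Oc1ccc(Br)cc1O)c1cc(O[Si](C(C)C)(C(C)C)C(C)C)cc(O[Si](C(C)C)(C(C)C)C(C)C)c1
F4 | step 11 | (1S,2S)-2-(4-bromo-2-hydroxyphenoxy)-1-[3,4-bis(triisopropylsilyloxy)phenyl]-2-[3,5-bis(triisopropylsilyloxy)phenyl]ethanol | O[C@@H](c1ccc(O[Si](C(C)C)(C(C)C)C(C)C)c(O[Si](C(C)C)(C(C)C)C(C)C)c1)[C@@H](Oc1ccc(Br)cc1O)c1cc(O[Si](C(C)C)(C(C)C)C(C)C)cc(O[Si](C(C)C)(C(C)C)C(C)C)c1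
F5 | step 8 | potassium 2-amino-5-bromophenyl sulfate | Nc1ccc(Br)cc1OS(=O)(=O)[O-].[K+]
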